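**Assumptions (one line each):** The target is natural (2R,3'E,7'E)-α-tocotrienol. Commercial (S)-Trolox and (E,E)-farnesol are available. The CIP descriptor changes from S to R on going from Trolox to the target, but the spatial arrangement at C2 is the same.

## Retrosynthetic overview
- α-Tocotrienol comes from its 6-O-acetate by deprotection. The acetate comes from a C1'–C2' disconnection into a chroman-2-ylmethyl radical (from iodide 4) and an (E,E)-farnesyl π-allyl-Ni species (from farnesyl acetate). The C1'–C2' bond is formed in a photochemical Ni cross-electrophile coupling, and the two E-trisubstituted alkenes come intact from farnesol.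
- Iodide 4 comes from the primary alcohol, which comes from the phenol-protected acid of (S)-Trolox.
- The chroman ring and the C2 quaternary stereocentre are already present in (S)-Trolox and are never touched. There is no ring-forming step.

## Route

**Step 1**
Reactants: 1, (S)-Trolox, (2S)-6-hydroxy-2,5,7,8-tetramethylchroman-2-carboxylic acid
Product: 2, (2S)-6-acetoxy-2,5,7,8-tetramethylchroman-2-carboxylic acid
Conditions: Ac2O, pyridine, cat. DMAP, CH2Cl2, 0 °C→rt; then H2O/THF workup to hydrolyse the mixed anhydride
Reagents that add atoms: acetic anhydride, CC(=O)OC(C)=O
Why: Phenol O-acetylation protects the phenol as an aryl acetate, which is stable to borane, Appel and photoredox conditions, and the C2 stereocentre is not involved.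

**Step 2**
Reactants: 2
Product: 3, [(2S)-6-acetoxy-2,5,7,8-tetramethylchroman-2-yl]methanol
Conditions: BH3·THF, THF, 0 °C→rt; MeOH quench
Reagents that add atoms: none
Why: Borane reduces carboxylic acids much faster than the hindered aryl acetate (flanked by two ortho methyls), and C2 is untouched.

**Step 3**
Reactants: 3
Product: 4, (2S)-2-(iodomethyl)-2,5,7,8-tetramethylchroman-6-yl acetate
Conditions: PPh3, I2, imidazole, toluene, 80 °C
Reagents that add atoms: iodine, II
Why: Appel iodination of a primary alcohol; the neopentyl centre is slow but works with heat, and the configuration at C2 is unaffected because only the exocyclic CH2 reacts.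

**Step 4**
Reactants: 5, (2E,6E)-farnesol
Product: 6, (2E,6E)-farnesyl acetate
Conditions: Ac2O, pyridine, cat. DMAP, CH2Cl2, 0 °C
Reagents that add atoms: acetic anhydride, CC(=O)OC(C)=O
Why: Plain acylation of a primary allylic alcohol gives the allylic acetate used as the π-allyl-Ni precursor, and the alkene geometries are untouched.

**Step 5 (key step)**
Reactants: 4 and 6
Product: 7, (2R)-α-tocotrienyl acetate
Conditions: 4 (1 equiv), 6 (2 equiv), 4CzIPN (2 mol %), NiBr2·dtbbpy (10 mol %), Bu3N (3 equiv), DMA, blue LEDs (450 nm), 25 °C, N2, 24 h
Reagents that add atoms: none
Why: Proposed new method: Bu3N is oxidised by excited 4CzIPN to an α-aminoalkyl radical, which abstracts iodine from 4 (halogen-atom transfer) to give the primary chroman-2-ylmethyl radical.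
- Ni(0), formed by reduction, inserts into farnesyl acetate to give a (σ/π-farnesyl)Ni(II) species. The alkyl radical adds to it, and C–C reductive elimination at the unhindered CH2 terminus gives the linear product with the E,E alkenes retained.
- The closest known reactions are Ni-catalysed alkyl–allyl reductive cross-electrophile coupling and photoredox/XAT–Ni coupling. The new element is applying them to a hindered β-aryloxy neopentyl iodide and a skipped trienyl allylic acetate. The radical must be captured by Ni faster than β-C–O fragmentation, and the ester-protected phenol disfavours that fragmentation.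
- No new stereocentre forms, and the C2 configuration is carried through unchanged.

**Step 6**
Reactants: 7
Product: 8, (2R)-α-tocotrienol, the target
Conditions: LiAlH4, THF, 0 °C→rt, N2; Rochelle salt workup
Reagents that add atoms: none
Why: Hydride cleaves the aryl acetate (reductive deacylation) and leaves the isolated trisubstituted alkenes and the C2 ether untouched.

## Checks
- Ring and substituents: 8 has a 6-hydroxy-2,5,7,8-tetramethylchroman with the 4,8,12-trimethyltrideca-3,7,11-trienyl chain on C2, as in the target SMILES.
- Carbon count: 13 (chroman core plus 4 Me) + 1 (C1') + 15 (farnesyl) = 29, giving C29H44O2.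
- Stereochemistry: C2 keeps the neighbour order (chain/COOH, O, CH3, C3) with tag @ through compounds 1–8. This is S for the acid and alcohol and R for the final product, because the priority order changes. Both alkenes remain E, as in (E,E)-farnesol.
- Every stereocentre (only C2) comes from (S)-Trolox and is never involved in a reaction.

## Compound list
1 | (S)-Trolox | OC(=O)[C@]1(C)CCc2c(C)c(O)c(C)c(C)c2O1 | starting material
2 | (2S)-6-acetoxy-Trolox | OC(=O)[C@]1(C)CCc2c(C)c(OC(C)=O)c(C)c(C)c2O1 | intermediate
3 | [(2S)-6-acetoxy-2,5,7,8-tetramethylchroman-2-yl]methanol | OC[C@]1(C)CCc2c(C)c(OC(C)=O)c(C)c(C)c2O1 | intermediate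
4 | (2S)-2-(iodomethyl)-2,5,7,8-tetramethylchroman-6-yl acetate | IC[C@]1(C)CCc2c(C)c(OC(C)=O)c(C)c(C)c2O1 | intermediate
5 | (2E,6E)-farnesol | CC(C)=CCC/C(C)=C/CC/C(C)=C/CO | starting material
6 | (2E,6E)-farnesyl acetate | CC(C)=CCC/C(C)=C/CC/C(C)=C/COC(C)=O | intermediate
7 | (2R)-α-tocotrienyl acetate | CC(C)=CCC/C(C)=C/CC/C(C)=C/CC[C@]1(C)CCc2c(C)c(OC(C)=O)c(C)c(C)c2O1 | intermediate
8 | (2R,3'E,7'E)-α-tocotrienol | CC(C)=CCC/C(C)=C/CC/C(C)=C/CC[C@]1(C)CCc2c(C)c(O)c(C)c(C)c2O1 | target

## Totals
Total steps: 6. Longest linear sequence: 5 steps (1→2→3→4→7→8).

## Three steps most likely to fail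
1. **Step 5 (proposed new step).** The primary 2-chromanylmethyl radical may open by β-C–O scission, the allyl coupling may give branched or Z products, and farnesyl acetate may homocouple.
   Fallback (known chemistry, different approach): oxidise alcohol 3 to the aldehyde (Dess–Martin). Run a Wittig reaction with farnesyl-triphenylphosphonium ylide to give the conjugated diene, then reduce selectively the disubstituted C1'=C2' bond with diimide (TsNHNH2/NaOAc). Remove the acetate with LiAlH4.
2. **Step 3.** Appel substitution at the neopentyl alcohol may be sluggish or incomplete.
   Fallback: skip the halide and use alcohol 3 directly in known NHC-activation (benzoxazolium) deoxygenative Ni/photoredox coupling with 6.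
3. **Step 2.** Borane may also reduce the aryl acetate.
   Fallback (reordered approach): reduce Trolox with LiAlH4 to the diol, peracetylate it with Ac2O, then selectively cleave only the primary acetate with K2CO3/MeOH (the hindered 6-OAc resists). This gives 3 by a different order of protection and reduction.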